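Readings and results come from a simulation on assumed constants.

The leftover of the dusk run is the part of the charge not found as target, 54.1% of the starting material at the last reading, yet its last two readings of target were 0.2784 M and 0.2752 M. These are the minutes of a short meeting on what that means for the winter run.

| flask | starting material | reagent | free catalyst | time |
|---|---|---|---|---|
| summer | 0.600 M | 0.900 M | 0.00300 M |  |
| autumn | 0.600 M | 0.450 M | 0.00300 M |  |
| dusk | 0.600 M | 0.900 M | 0.00900 M |  |
| winter | 3.00 M | 0.900 M | 0.00300 M | 3.8 min |

- summer run (time / min: [target] / M): 0.29: 0.0218; 0.88: 0.0587; 1.7: 0.0964; 2.7: 0.1198; 3.8: 0.1389
- autumn run (time / min: [target] / M): 0.29: 0.0094; 0.88: 0.0321; 1.7: 0.0497; 2.7: 0.0688; 3.8: 0.0818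
- dusk run (time / min: [target] / M): 0.29: 0.0683; 0.88: 0.1680; 1.7: 0.2448; 2.7: 0.2784; 3.8: 0.2752

(readings scatter by 0.002 M)

- Overall: starting material + reagent -> target, with free catalyst as catalyst.
- Constant volume, constant temperature.
- Readings of a species count what is bound in complexes too.
- "The second partner" is reagent.
- An order is taken over about fifteen percent of the charge, up and down.

- apparent order in [free catalyst] of the starting rate, round the charge of the summer run (the rate where two percent of its starting material have turned into target)
- apparent order in [reagent] of the starting rate, round the charge of the summer run (the rate where two percent of its starting material have turned into target)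
- target in the winter run at 3.8 min, as a share of the starting material charged

The bench chemist read the starts from the first readings. Autumn's rate stood at 0.431 of summer's on 0.500 of the reagent, and dusk's at 3.13 times summer's on 3.00 times the catalyst, so she put both orders near one.

The kineticist asked what end state dusk was approaching, and compared the runs at like target, where the catalysed reaction and its reversal, with nothing else at work, leave like amounts of starting material and reagent. Dusk gained 0.169 M min⁻¹ between its first two readings, and summer gained 0.0174 M min⁻¹ between its last two, so dusk was faster by a factor of 9.71, more than the catalyst ratio. A reversal carried by the catalyst keeps the catalyst ratio, he argued, so dusk's flat end is making meeting a loss, not an equilibrium.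

No run varied the starting material, so the chair bracketed the winter run. If rate follows that charge in proportion, summer's share, 23.2%, is a ceiling for winter and not a value: that share of the winter charge is 0.695 M of target against 0.900 M of reagent, a far larger part of the reagent than summer's target took. If the catalyst is already full, with the catalyst-substrate complex as its resting state, the larger charge adds no speed. Winter then holds summer's target, and the share is 4.63%, the flat share: summer's target at 3.8 min over the winter charge of starting material. The chair committed to between 4.63% and 9.26%, a bet the runs do not test, resting on catalyst charged far below starting material.

The forecast gave 1 (0.85 to 1.15) for the catalyst order, 0.95 (0.7 to 1.15) for the reagent order and 19% (9% to 23.5%) for the winter share, with the remark that “saturation would give much less”.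

The flask gives orders of 1.1 and 1.0 and a winter share of 6.15%.

    free catalyst + starting material ⇌ catalyst-substrate complex, settled at all times (11.20 M⁻¹)
    catalyst-substrate complex + reagent → target + free catalyst + by-product (35.76 M⁻¹ min⁻¹)
    free catalyst + reagent → spent catalyst + reagent (1.056 M⁻¹ min⁻¹)
    target → decomposed product (0.2232 min⁻¹)

From the start of the winter run 97.1% of the catalyst stood as catalyst-substrate complex, against 87.0% at the summer charge, and target was made while that complex met reagent, while the target already present turned into decomposed product at 0.223 min⁻¹. At 3.8 min the winter run, on 5.00 times summer's charge of starting material, held 0.184 M of target, which is 1.33 times the flat share.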